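**Plan** (locants are those of the 2,3-dihydrobenzofuran core of the target: O1, C2, C3, C3a, C4–C7, C7a)
1. Retrosynthesis: the O1–C2 bond is cut and C2 is re-joined to C3a (retro-Cloke–Wilson), so the five-membered ring (O1, C2, C3, C3a, C7a) comes from a cyclopropane (C2, C3, C3a) spiro-fused at C3a to the six-membered ring.
2. Both cyclopropane bonds to C3a are then cut: a carbene at C3a (the only ring CH of isobutyrylfilicinic acid, stored as a diazo compound) plus the vinyl group of (R)-linalool. The six-membered ring goes back to phloroglucinol (two C5–CH3 bonds, the C7–acyl bond).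
3. Enabling feature: C3a lies between the C4 and C7a carbonyls and can leave as an enolate, and the tertiary hydroxyl sits on the carbon attached to C2. Its alkoxide opens C2–C3a from the rear, and the oxygen on C7a re-closes on C2.
4. Forward: six-membered ring first (acylation, dearomatising gem-dimethylation, diazo transfer), then the three-membered ring (carbene transfer to silylated linalool), then expansion to the five-membered ring with loss of the silyl helper.
5. Stereochemistry: the carbinol centre is that of (R)-(−)-linalool and is never a reaction centre. C2 is set in the cyclopropanation under catalyst control and carried into the dihydrofuran with net retention (two inversions).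

Key step: step 6

Remark: the enolised tricarbonyl unit is written as one arbitrary tautomer in each SMILES (the exocyclic enol of the target is the same compound as its 6-hydroxy-7-isobutyryl form), and the enantiomeric purity of the carbinol centre is that of the commercial (R)-(−)-linalool.

**Step 1**
Reactants: 1 phloroglucinol; 2 isobutyryl chloride
Product: 3 2-methyl-1-(2,4,6-trihydroxyphenyl)propan-1-one (phlorisobutyrophenone)
Conditions: AlCl3 (4 equiv), CH2Cl2/MeNO2, 0 °C → reflux; 1 M HCl
Reagents that add atoms: isobutyryl chloride (2), CC(C)C(Cl)=O
Why: Friedel–Crafts C-acylation of the very electron-rich triphenol, whose three ring positions are equivalent and whose ketone product is deactivated against a second acylation.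

**Step 2**
Reactants: 3 phlorisobutyrophenone; 4 iodomethane
Product: 5 3,5-dihydroxy-6,6-dimethyl-4-(2-methylpropanoyl)cyclohexa-2,4-dien-1-one (isobutyrylfilicinic acid)
Conditions: NaOMe (3 equiv), MeI (2.2 equiv), MeOH, 0 °C → rt; 1 M HCl
Reagents that add atoms: iodomethane (4), CI
Why: Dearomatising double C-methylation of an acylphloroglucinol, in which the polyphenolate in methanolic methoxide alkylates at one unsubstituted ring carbon twice to give the gem-dimethyl cyclohexadienone; over- and under-methylated by-products should be removable by chromatography.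

**Step 3**
Reactants: 5 isobutyrylfilicinic acid; 6 4-acetamidobenzenesulfonyl azide (p-ABSA)
Product: 7 6-diazo-3-hydroxy-4,4-dimethyl-2-(2-methylpropanoyl)cyclohex-2-ene-1,5-dione
Conditions: p-ABSA (1.1 equiv), Et3N (2.5 equiv), MeCN, 0 °C → rt
Reagents that add atoms: 4-acetamidobenzenesulfonyl azide (6), CC(=O)Nc1ccc(cc1)S(=O)(=O)N=[N+]=[N-]
Why: Regitz diazo transfer to the only C–H carbon flanked by two ring carbonyls, the acyl-bearing carbon being fully substituted and therefore expected to be inert under these mild conditions.

**Step 4**
Reactants: 8 (R)-(−)-linalool; 9 triethylsilyl trifluoromethanesulfonate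
Product: 10 (R)-triethyl[(3,7-dimethylocta-1,6-dien-3-yl)oxy]silane
Conditions: TESOTf (1.2 equiv), 2,6-lutidine (1.5 equiv), CH2Cl2, −78 → 0 °C
Reagents that add atoms: triethylsilyl trifluoromethanesulfonate (9), CC[Si](CC)(CC)OS(=O)(=O)C(F)(F)F
Why: Silylation of a hindered tertiary alcohol with a silyl triflate and 2,6-lutidine, which leaves the carbinol centre untouched, blocks carbenoid O–H insertion in step 5 and stores the alkoxide that fluoride releases in step 6.

**Step 5**
Reactants: 7 diazo trione; 10 linalool triethylsilyl ether
Product: 11 (1R)-6-hydroxy-7,7-dimethyl-1-[(2R)-6-methyl-2-(triethylsilyloxy)hept-5-en-2-yl]-5-(2-methylpropanoyl)spiro[2.5]oct-5-ene-4,8-dione (both epimers at the spiro carbon)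
Conditions: Rh2(NTTL)4 (1 mol %, enantiomer giving the (1R) product), 10 (3 equiv, excess recovered), 7 added over 6 h, PhCF3, 40 °C
Reagents that add atoms: none
Why: Rh(II)-carbenoid cyclopropanation of a terminal alkene by a 2-diazo-1,3-dione, in which the carbenoid should add end-on to the unhindered =CH2 of the vinyl group (attack on the trisubstituted alkene would join two fully substituted carbons next to the spiro centre), the cyclopropane CH stereocentre being set under catalyst control by the chiral tert-leucinate paddlewheel because the allylic quaternary centre gives little bias of its own, while the spiro configuration is immaterial since that carbon becomes sp2 in step 6.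

**Step 6**
Reactants: 11 silylated spirocyclopropane
Product: 14 (2S)-6-hydroxy-2-[(2R)-2-hydroxy-6-methylhept-5-en-2-yl]-5,5-dimethyl-7-(2-methylpropanoyl)-2,3-dihydro-1-benzofuran-4(5H)-one (the target), via spirocyclopropyl carbinolate 12 (not isolated), via epoxy enolate 13 (not isolated)
Conditions: TBAF (3 equiv, 1 M in THF), THF, 0 → 40 °C; then aq. NH4Cl
Reagents that add atoms: none
Why: Proposed new method: fluoride cleaves the Si–O bond and unveils a tetrabutylammonium tertiary alkoxide on the carbon attached to the cyclopropane CH; this alkoxide displaces C3a from that CH by rear-side attack (3-exo-tet, inversion) because C3a leaves as the enolate held between the C4 and C7a carbonyls (a far weaker base than the alkoxide, with ring strain roughly unchanged from cyclopropane to oxirane), and the enolate oxygen on C7a then opens the transient 2,3-epoxide at the same CH (second inversion), which closes the dihydrofuran and returns the tertiary alkoxide. The closest known reaction type is the nucleophile-catalysed Cloke–Wilson rearrangement of spiro-activated cyclopropyl ketones (iodide, amine or phosphine: SN2 opening, then SN2 O-closure), here run with a nucleophile that the substrate carries itself, and its second half is the established base-mediated cyclisation of an enol onto a 2,3-epoxy chain. An acid-promoted Cloke–Wilson is avoided because the CH bears no cation-stabilising group and a cation there would invite pinacol shifts of the neighbouring carbinol, while an external nucleophile would attack the unhindered CH2 of the cyclopropane. The only ring closed for good is the dihydrofuran (5-exo-tet; the transient oxirane forms 3-exo-tet), its stereocentre C2 is fixed by the cyclopropane CH of 11 through two inversions (net retention), and the carbinol centre keeps the linalool configuration since its C–O bond is never broken. The step needs cleavage of C2–C3a and not C3–C3a, which the position of the alkoxide secures (only the adjacent CH can be reached and only C3a is a leaving group), and 5-exo instead of 6-endo epoxide opening, which the basic SN2 conditions secure (secondary CH against the fully substituted carbinol carbon). It also needs closure through the oxygen on C7a and not the one on C4: the oxygen on C7a is the common terminus of the two anionic π-systems of the dianion (the new C3a enolate and the acyl-triketonate) and is left unchelated by the tetrabutylammonium counter-ion, so it should be the more nucleophilic, and this is the ring fusion found in the natural congeners.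

**Compound list**
1 | phloroglucinol (benzene-1,3,5-triol) | Oc1cc(O)cc(O)c1 | starting material
2 | isobutyryl chloride | CC(C)C(Cl)=O | starting material
3 | 2-methyl-1-(2,4,6-trihydroxyphenyl)propan-1-one | CC(C)C(=O)c1c(O)cc(O)cc1O | intermediate
4 | iodomethane | CI | starting material
5 | 3,5-dihydroxy-6,6-dimethyl-4-(2-methylpropanoyl)cyclohexa-2,4-dien-1-one (isobutyrylfilicinic acid) | CC(C)C(=O)C1=C(O)C(C)(C)C(=O)C=C1O | intermediate
6 | 4-acetamidobenzenesulfonyl azide | CC(=O)Nc1ccc(cc1)S(=O)(=O)N=[N+]=[N-] | starting material
7 | 6-diazo-3-hydroxy-4,4-dimethyl-2-(2-methylpropanoyl)cyclohex-2-ene-1,5-dione | CC(C)C(=O)C1=C(O)C(C)(C)C(=O)C(=[N+]=[N-])C1=O | intermediate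
8 | (R)-(−)-linalool, (3R)-3,7-dimethylocta-1,6-dien-3-ol | C=C[C@](C)(O)CCC=C(C)C | starting material
9 | triethylsilyl trifluoromethanesulfonate | CC[Si](CC)(CC)OS(=O)(=O)C(F)(F)F | starting material
10 | (R)-triethyl[(3,7-dimethylocta-1,6-dien-3-yl)oxy]silane | C=C[C@](C)(O[Si](CC)(CC)CC)CCC=C(C)C | intermediate
11 | (1R)-6-hydroxy-7,7-dimethyl-1-[(2R)-6-methyl-2-(triethylsilyloxy)hept-5-en-2-yl]-5-(2-methylpropanoyl)spiro[2.5]oct-5-ene-4,8-dione, spiro carbon as both epimers | CC(C)=CCC[C@@](C)(O[Si](CC)(CC)CC)[C@@H]1CC12C(=O)C(C)(C)C(O)=C(C(=O)C(C)C)C2=O | intermediate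
12 | (1R)-6-hydroxy-1-[(2R)-2-hydroxy-6-methylhept-5-en-2-yl]-7,7-dimethyl-5-(2-methylpropanoyl)spiro[2.5]oct-5-ene-4,8-dione, formed as its tetrabutylammonium alkoxide (SMILES of the neutral form) | CC(C)=CCC[C@@](C)(O)[C@@H]1CC12C(=O)C(C)(C)C(O)=C(C(=O)C(C)C)C2=O | intermediate
13 | 3,5-dihydroxy-6,6-dimethyl-2-{[(2R,3R)-3-methyl-3-(4-methylpent-3-en-1-yl)oxiran-2-yl]methyl}-4-(2-methylpropanoyl)cyclohexa-2,4-dien-1-one, formed as its enolate (SMILES of the neutral form) | CC(C)=CCC[C@@]3(C)O[C@@H]3CC1=C(O)C(C(=O)C(C)C)=C(O)C(C)(C)C1=O | intermediate
14 | (2S)-6-hydroxy-2-[(2R)-2-hydroxy-6-methylhept-5-en-2-yl]-5,5-dimethyl-7-(2-methylpropanoyl)-2,3-dihydro-1-benzofuran-4(5H)-one, CNP0317212.1 | CC(C)=CCC[C@@](C)(O)[C@@H]1CC2=C(O1)/C(=C(/O)C(C)C)C(=O)C(C)(C)C2=O | target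

**Total step count:** 6. **Longest linear sequence:** 5 (steps 1, 2, 3, 5, 6).

**Steps most likely to fail**

Step 6 (Proposed new method). The unveiled alkoxide may add reversibly to a ring carbonyl and not displace C3a, or fluoride may open the cyclopropane at its CH2. The enolate may also close through the oxygen on C4 (regioisomeric ring fusion) or in the 6-endo mode. The fallback uses known chemistry in the aromatic series, where the competing oxygen is blocked, and sets out from 3. Selective methoxymethylation of the non-chelated para-hydroxyl (MOMCl, i-Pr2NEt, CH2Cl2, 0 °C) should give 1-[2,6-dihydroxy-4-(methoxymethoxy)phenyl]-2-methylpropan-1-one F1. Geraniol is epoxidised by Sharpless asymmetric epoxidation with D-(−)-diisopropyl tartrate to (2R,3R)-2,3-epoxygeraniol F2, which is oxidised (Dess–Martin periodinane, NaHCO3) to (2S,3R)-2,3-epoxygeranial F3. Reductive C-alkylation of F1 with F3 (L-proline, Hantzsch ester, the ortho-quinone methide being reduced in situ) should give the epoxy-alkylated phenol F4. Its only free ortho-hydroxyl opens the epoxide 5-exo with inversion (K2CO3, MeOH) to the MOM-protected dihydrobenzofuran F5. MOM removal (PPTS, MeOH, 50 °C) gives the 4,6-diol F6, and dearomatising gem-dimethylation at C5 under the conditions of step 2 comes back to the route at 14.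

Step 5. The carbenoid may be consumed by the trisubstituted alkene or by the enol O–H of a second molecule, and the facial selectivity at the cyclopropane CH may be poor. The sense of induction is to be established on the first run. The fallback bypasses the carbene, sets out from 5 and comes back at 13. Compound 5 is C-alkylated reductively with the epoxy aldehyde F3 described above (L-proline, Hantzsch ester, CH2Cl2), which should give the epoxy enol 13 with both stereocentres set by the Sharpless epoxidation. K2CO3 in MeOH (the second half of step 6) then closes 13 to 14.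

Step 3. Diazo transfer may strip the isobutyryl group (deacylative transfer), or the diazo compound may decompose through its own acidic enol. The fallback stores the carbene as an iodonium ylide, sets out from 5 and comes back at 11. Compound 5 with PhI(OAc)2 and KOH in MeOH at 0 °C should give the phenyliodonium ylide F7, which replaces 7 in step 5 (same Rh catalyst, or Cu(acac)2).

**Further compounds**
F1 | step 6 | 1-[2,6-dihydroxy-4-(methoxymethoxy)phenyl]-2-methylpropan-1-one | CC(C)C(=O)c1c(O)cc(OCOC)cc1O
F2 | step 6 | [(2R,3R)-3-methyl-3-(4-methylpent-3-en-1-yl)oxiran-2-yl]methanol, (2R,3R)-2,3-epoxygeraniol | CC(C)=CCC[C@@]1(C)O[C@@H]1CO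
F3 | step 6 | (2S,3R)-3-methyl-3-(4-methylpent-3-en-1-yl)oxirane-2-carbaldehyde | CC(C)=CCC[C@@]1(C)O[C@@H]1C=O
F4 | step 6 | 1-[2,6-dihydroxy-4-(methoxymethoxy)-3-{[(2R,3R)-3-methyl-3-(4-methylpent-3-en-1-yl)oxiran-2-yl]methyl}phenyl]-2-methylpropan-1-one | CC(C)=CCC[C@@]1(C)O[C@@H]1Cc1c(O)c(C(=O)C(C)C)c(O)cc1OCOC
F5 | step 6 | 1-[(2S)-6-hydroxy-2-[(2R)-2-hydroxy-6-methylhept-5-en-2-yl]-4-(methoxymethoxy)-2,3-dihydro-1-benzofuran-7-yl]-2-methylpropan-1-one | CC(C)=CCC[C@@](C)(O)[C@@H]1Cc2c(O1)c(C(=O)C(C)C)c(O)cc2OCOC
F6 | step 6 | 1-[(2S)-4,6-dihydroxy-2-[(2R)-2-hydroxy-6-methylhept-5-en-2-yl]-2,3-dihydro-1-benzofuran-7-yl]-2-methylpropan-1-one | CC(C)=CCC[C@@](C)(O)[C@@H]1Cc2c(O1)c(C(=O)C(C)C)c(O)cc2O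
F0 | step 5 | none | none
F7 | step 3 | phenyliodonium ylide of isobutyrylfilicinic acid | CC(C)C(=O)C1=C(O)C(C)(C)C(=O)[C-]([I+]c2ccccc2)C1=O
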